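(The rate constants are invented; what happens was integrated by code.)

The ratio of the constant for a unit leaving a chain to the constant for a unit joining one, 5.53 mM, is the free monomer at which a living end gains and loses at the same pace, the ceiling concentration. With it I want to choose the recipe for the next run and judge whether its time is long enough.

- birch: free monomer 0.050 M; initiator 1.2 mM; time 12 h
- alder: free monomer 0.025 M; initiator 1.2 mM; time 12 h

- which of the two ends with the longer chains by the average number of monomer units in a chain (chains begun, living or dead) ("neither" if they lie within 10%) (birch / alder / neither)
- average number of monomer units in a chain (chains begun, living or dead) at the end, birch
- average number of monomer units in a chain (chains begun, living or dead) at the end, alder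

- the average divides the monomer in chains by the number of chains begun, living and dead together
- run time (birch): 12 h

    free monomer + initiator → living end + monomer in chains (k1 = 0.086 /M/s)
    free monomer + living end → monomer in chains + living end, rate k2*[living end]*[free monomer] (k2 = 0.038 /M/s)
    monomer in chains + living end → free monomer + living end, rate k3*[living end] as long as [monomer in chains] is above zero (k3 = 2.1 × 10⁻⁴ /s)
    free monomer → uncatalysed product (k4 = 1.0 × 10⁻⁶ /s)

Even in alder, each initiator lasts about 7.75 min, which is far shorter than the closing time 6.09 h, so I take the living end as equal to the initiator charge from the start. Each chain has then taken one unit, and the free monomer closes its gap to the ceiling in pseudo-first-order fashion. Birch and alder carry the same initiator charge, so they share that closing time. I count turns, a turn being one closing time passed: the run allows 1.97, which leaves 13.9% of the gap open. I leave out the uncatalysed step, since its half-life of 190 h is much longer than the run.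

Birch then holds 11.6 mM of free monomer, and dividing what has left it by the initiator charge gives a length of 32.0. Alder holds 8.07 mM and reaches 14.1, which is shorter. The gap still open in birch is worth 5.03 units a chain. I would charge birch for its longer chains and accept that gap at the planned time.

The forecast names birch, with 31.4 for birch and 13.8 for alder, on the ground that “12 h covers about two time constants”. It takes off the uncatalysed loss that I dropped, and its birch length lies below mine.

The flask gives birch, with 31.4 for birch and 13.8 for alder. Now take birch read at 3.0 h instead. That time allows 0.492 turns, which leaves 61.1% of the gap open. Free monomer should then stand at 32.0 mM, or 63.9% of the charge, and the length at 15.0. That flask, read at 3.0 h, holds 64% of its charged free monomer unbound and has a length of 14.7.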